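**Plan**

Locants C1–C8 are those of the 6-oxabicyclo[3.2.1]octan-7-one core. C5 is a tertiary carbinol carbon that carries isopropenyl and is bonded to C8, and the lactone carbonyl C7 sits on the quaternary C1 next to C8; C5 can therefore be an isopropenyl ketone, C8 the γ carbon of an allyl nucleophile, and C7 one of two equal esters on C1.
Retrosynthesis: cut the bond between the side-chain CH2 and C3 of the butenolide (B-alkyl Suzuki coupling) and the two-carbon link of the C8 propanoate (cross-metathesis, then reduction); then O6–C7 and C5–C8 together; then C4–C5 and C5–isopropenyl (carbonylative coupling), C1–C8 (malonate to propiolate) and C1–C2 (allylic alkylation).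
Forward: dimethyl malonate is crotylated and vinylated to an acyclic chain carrying ketone, allyl bromide and malonate; one chromium-mediated step closes first the cyclohexane (C5–C8) and then the γ-lactone (O6–C7); the C1 ester and the C8 vinyl group are then grown into the two side chains.
Stereochemistry: C2 (R) comes from an iridium-catalysed asymmetric allylic alkylation; C5, C8 and C1 follow from C2 in the key step through an all-equatorial chair whose axial alkoxide picks one of the two esters.
Key step: step 8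

Remark: the (Sa,S,S) phosphoramidite L from (S)-BINOL and bis[(S)-1-phenylethyl]amine is taken to give the R branched malonate 4, the sense expected with (E)-allyl carbonates and malonate; were the sense reversed, its enantiomer would be used.

**Route**

Step 1
Reactants: 1 (2E)-but-2-en-1-ol
Product: 2 (2E)-but-2-en-1-yl methyl carbonate
Conditions: ClCO2Me, pyridine, CH2Cl2, 0 °C
Reagents that add atoms: methyl chloroformate, COC(=O)Cl
Why: O-acylation of the primary allylic alcohol by the chloroformate (carbonate formation) installs the ionisable leaving group needed for iridium allyl chemistry and leaves the E alkene untouched.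

Step 2
Reactants: 2 (2E)-but-2-en-1-yl methyl carbonate, 3 dimethyl malonate
Product: 4 dimethyl 2-[(2R)-but-3-en-2-yl]propanedioate
Conditions: [Ir(cod)Cl]2 (2 mol %), L (4 mol %), TBD (8 mol %), THF, rt
Reagents that add atoms: none
Why: In this iridium-catalysed asymmetric allylic alkylation the methoxide released on ionisation of the carbonate deprotonates the malonate, the cyclometallated iridium–phosphoramidite allyl complex directs attack to the substituted terminus, and the chiral ligand fixes the face, so the branched product should form with R configuration at the future C2.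

Step 3
Reactants: 4 dimethyl 2-[(2R)-but-3-en-2-yl]propanedioate, 5 methyl propiolate
Product: 6 trimethyl (1E,4R)-4-methylhexa-1,5-diene-1,3,3-tricarboxylate
Conditions: NaH (10 mol %), THF, 0 °C to rt; then I2 (5 mol %), CH2Cl2, rt
Reagents that add atoms: none
Why: Base-catalysed Michael addition of the tertiary malonate anion to the unhindered sp carbon of the propiolate builds the quaternary carbon (future C1) with the vinylic C8 attached, iodine-catalysed equilibration should converge the geometric isomers on the far less strained E enoate, and C2 is not acidic and stays untouched.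

Step 4
Reactants: 6 trimethyl (1E,4R)-4-methylhexa-1,5-diene-1,3,3-tricarboxylate
Product: 7 dimethyl 2-[(2R)-but-3-en-2-yl]-2-[(1E)-3-hydroxyprop-1-en-1-yl]propanedioate
Conditions: iBu2AlH (2.1 equiv), CH2Cl2, −78 °C; aq. potassium sodium tartrate
Reagents that add atoms: none
Why: The 1,2-reduction of an ester by iBu2AlH should select the exposed, more Lewis-basic conjugated ester over the two neopentyl malonate esters on the fully substituted carbon, and the E geometry keeps the new hydroxyl out of reach of those esters so that no lactone forms.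

Step 5
Reactants: 7 dimethyl 2-[(2R)-but-3-en-2-yl]-2-[(1E)-3-hydroxyprop-1-en-1-yl]propanedioate
Product: 8 dimethyl 2-[(2R)-but-3-en-2-yl]-2-[(1E)-3-{[tert-butyl(dimethyl)silyl]oxy}prop-1-en-1-yl]propanedioate
Conditions: TBSCl, imidazole, CH2Cl2, 0 °C to rt
Reagents that add atoms: tert-butyl(chloro)dimethylsilane, CC(C)(C)[Si](C)(C)Cl
Why: Imidazole-promoted silyl ether formation masks the hydroxyl, which would otherwise consume borane and trap the acylpalladium species of the next step as an ester.

Step 6
Reactants: 8 dimethyl 2-[(2R)-but-3-en-2-yl]-2-[(1E)-3-{[tert-butyl(dimethyl)silyl]oxy}prop-1-en-1-yl]propanedioate, 9 2-iodoprop-1-ene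
Product: 11 dimethyl 2-[(1E)-3-{[tert-butyl(dimethyl)silyl]oxy}prop-1-en-1-yl]-2-[(2R)-6-methyl-5-oxohept-6-en-2-yl]propanedioate, via alkylborane 10 (not isolated)
Conditions: 9-BBN (1.2 equiv), THF, rt; then 9 (1.5 equiv), CO (1 atm), Pd(PPh3)4 (5 mol %), K3PO4 (3 equiv), benzene, rt
Reagents that add atoms: carbon monoxide, [C-]#[O+]
Why: Anti-Markovnikov hydroboration with 9-BBN takes the monosubstituted vinyl group in preference to the internal alkene, and carbonylative Suzuki–Miyaura coupling of the B-alkyl-9-BBN with the iodoalkene (oxidative addition, CO insertion, alkyl transfer from the phosphate-activated borane, reductive elimination) should deliver the isopropenyl ketone, the quaternary malonate being unable to enolise under K3PO4.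

Step 7
Reactants: 11 dimethyl 2-[(1E)-3-{[tert-butyl(dimethyl)silyl]oxy}prop-1-en-1-yl]-2-[(2R)-6-methyl-5-oxohept-6-en-2-yl]propanedioate
Product: 12 dimethyl 2-[(1E)-3-bromoprop-1-en-1-yl]-2-[(2R)-6-methyl-5-oxohept-6-en-2-yl]propanedioate
Conditions: Ph3PBr2 (1.3 equiv), CH2Cl2, 0 °C to rt
Reagents that add atoms: triphenylphosphine dibromide, BrP(Br)(c1ccccc1)(c1ccccc1)c1ccccc1
Why: Triphenylphosphine dibromide converts primary silyl ethers directly into bromides (silyl transfer to bromide, then SN2 displacement of the alkoxyphosphonium ion as in an Appel reaction) under neutral conditions that spare the enone, and either allylic regioisomer of the bromide would lead to the same allylchromium species.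

Step 8
Reactants: 12 dimethyl 2-[(1E)-3-bromoprop-1-en-1-yl]-2-[(2R)-6-methyl-5-oxohept-6-en-2-yl]propanedioate
Product: 15 methyl (1R,2R,5S,8R)-8-ethenyl-2-methyl-7-oxo-5-(prop-1-en-2-yl)-6-oxabicyclo[3.2.1]octane-1-carboxylate, via allylchromium dichloride 13 (not isolated), via chromium alkoxide 14 (not isolated)
Conditions: CrCl2 (5 equiv), THF (0.01 M), 0 °C to rt, then 45 °C
Reagents that add atoms: none
Why: Two equivalents of CrCl2 (divalent chromium) reduce the allylic C–Br bond to the allylchromium dichloride 13 (trivalent chromium), whose termini equilibrate by 1,3-metallotropy and which adds through its γ carbon (C8) to the ketone carbon (C5) with chromium bound to the carbonyl oxygen, the closest known reaction type being the intramolecular Nozaki–Hiyama allylation of ketones. The C5–C8 bond closes the cyclohexane in a 6-exo-trig mode, and the chromium alkoxide 14, held 1,3-diaxial to one ester on C1, closes the γ-lactone O6–C7 by 5-exo-trig acyl substitution with loss of methoxide, as chromium alkoxides do in the CrCl2 route to α-methylene-γ-butyrolactones. C5 and C8 are controlled by the forming chair: the C2 methyl group sits equatorial, one of the geminal esters on C1 is necessarily axial and so disfavours an axial isopropenyl group at C5, which puts the small oxygen axial, and the Cr–O link to the allyl unit requires the nascent vinyl group to be gauche to that oxygen and hence equatorial at C8 (a cis-fused bicyclic transition state, reachable from the Z σ-allyl form or a boat-like Cr–O–C5–C8–C=C array). C1 becomes stereogenic because only the ester cis to the axial alkoxide can be reached, which differentiates the two diastereotopic esters. The step needs 1,2- rather than 1,4-addition and γ rather than α attack, both secured by ring size (six- against eight-membered) and by the oxophilic closed transition state, and it needs the all-equatorial diastereomer, secured by the single C2 stereocentre and the quaternary diester.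

Step 9
Reactants: 15 methyl (1R,2R,5S,8R)-8-ethenyl-2-methyl-7-oxo-5-(prop-1-en-2-yl)-6-oxabicyclo[3.2.1]octane-1-carboxylate
Product: 16 (1R,2R,5S,8R)-8-ethenyl-2-methyl-7-oxo-5-(prop-1-en-2-yl)-6-oxabicyclo[3.2.1]octane-1-carboxylic acid
Conditions: LiI (10 equiv), EtOAc, reflux; 1 M HCl work-up
Reagents that add atoms: none
Why: Iodide attacks the ester methyl group in an SN2 O-demethylation (the dealkylation stage of a Krapcho reaction), helped by lithium chelation between the two geminal carbonyl groups, while the lactone cannot be opened this way because its alkyl carbon is a tertiary bridgehead, and the acid cannot decarboxylate because that would need a bridgehead enol.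

Step 10
Reactants: 16 (1R,2R,5S,8R)-8-ethenyl-2-methyl-7-oxo-5-(prop-1-en-2-yl)-6-oxabicyclo[3.2.1]octane-1-carboxylic acid
Product: 18 (1R,2R,5S,8R)-8-ethenyl-2-methyl-7-oxo-5-(prop-1-en-2-yl)-6-oxabicyclo[3.2.1]octane-1-carbaldehyde, via acid chloride 17 (not isolated)
Conditions: (COCl)2, DMF (cat.), CH2Cl2, 0 °C to rt; then LiAlH(OtBu)3 (1.1 equiv), THF, −78 °C
Reagents that add atoms: none
Why: The acid is turned into its chloride by the Vilsmeier reagent from oxalyl chloride and DMF, and partial reduction of the acid chloride with the bulky hydride LiAlH(OtBu)3 at −78 °C should stop at the aldehyde while the hindered lactone does not react, the aldehyde having no α hydrogen and so no way to epimerise.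

Step 11
Reactants: 18 (1R,2R,5S,8R)-8-ethenyl-2-methyl-7-oxo-5-(prop-1-en-2-yl)-6-oxabicyclo[3.2.1]octane-1-carbaldehyde, 19 methyl acrylate
Product: 20 methyl (2E)-3-[(1R,2R,5S,8R)-1-formyl-2-methyl-7-oxo-5-(prop-1-en-2-yl)-6-oxabicyclo[3.2.1]octan-8-yl]prop-2-enoate
Conditions: 19 (10 equiv), second-generation Hoveyda–Grubbs catalyst [RuCl2(SIMes)(=CH-C6H4-2-OiPr)] (5 mol %), CH2Cl2, 40 °C
Reagents that add atoms: none
Why: Olefin cross-metathesis pairs the monosubstituted C8 vinyl group with the electron-poor acrylate to give the E enoate, while the 1,1-disubstituted isopropenyl group on a quaternary carbon and the aldehyde stay out of the catalytic cycle.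

Step 12
Reactants: 20 methyl (2E)-3-[(1R,2R,5S,8R)-1-formyl-2-methyl-7-oxo-5-(prop-1-en-2-yl)-6-oxabicyclo[3.2.1]octan-8-yl]prop-2-enoate
Product: 21 methyl (2E)-3-[(1R,2R,5S,8R)-1-ethenyl-2-methyl-7-oxo-5-(prop-1-en-2-yl)-6-oxabicyclo[3.2.1]octan-8-yl]prop-2-enoate
Conditions: Ph3PCH3Br (1.3 equiv), KN(SiMe3)2 (1.2 equiv), THF, −78 to 0 °C
Reagents that add atoms: methyltriphenylphosphonium bromide, C[P+](c1ccccc1)(c1ccccc1)c1ccccc1.[Br-]
Why: Wittig methylenation with the unstabilised ylide is fastest at the aldehyde, so at low temperature and with no excess amide base the neopentyl formyl group should become the C1 vinyl group while the enoate, the lactone and the C8–H position are left alone.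

Step 13
Reactants: 21 methyl (2E)-3-[(1R,2R,5S,8R)-1-ethenyl-2-methyl-7-oxo-5-(prop-1-en-2-yl)-6-oxabicyclo[3.2.1]octan-8-yl]prop-2-enoate
Product: 22 methyl 3-[(1R,2R,5S,8R)-1-ethenyl-2-methyl-7-oxo-5-(prop-1-en-2-yl)-6-oxabicyclo[3.2.1]octan-8-yl]propanoate
Conditions: [(Ph3P)CuH]6 (0.4 equiv), H2O (3 equiv), benzene, rt
Reagents that add atoms: none
Why: Copper hydride conjugate reduction delivers hydride to the β carbon of the enoate and water protonates the copper enolate, a 1,4-reduction that does not touch the isolated vinyl and isopropenyl groups or the lactone.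

Step 14
Reactants: 22 methyl 3-[(1R,2R,5S,8R)-1-ethenyl-2-methyl-7-oxo-5-(prop-1-en-2-yl)-6-oxabicyclo[3.2.1]octan-8-yl]propanoate, 23 3-bromofuran-2(5H)-one
Product: 25 methyl 3-[(1R,2R,5S,8R)-2-methyl-7-oxo-1-[2-(2-oxo-2,5-dihydrofuran-3-yl)ethyl]-5-(prop-1-en-2-yl)-6-oxabicyclo[3.2.1]octan-8-yl]propanoate, via alkylborane 24 (not isolated)
Conditions: Sia2BH (1.3 equiv, from BH3·SMe2 and 2-methylbut-2-ene), THF, 0 °C; then 23 (1.5 equiv), Pd(dppf)Cl2 (10 mol %), AsPh3 (10 mol %), aq. K3PO4, DMF, rt
Reagents that add atoms: none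
Why: Disiamylborane, whose rate falls steeply with substitution at the internal alkene carbon, should hydroborate the monosubstituted C1 vinyl group anti-Markovnikov and leave the isopropenyl group on the quaternary C5, and the primary alkyl group of the borane is then transferred to C3 of the bromobutenolide in a B-alkyl Suzuki–Miyaura coupling under mild phosphate base.

**Compound list**

1 | (2E)-but-2-en-1-ol | C/C=C/CO | starting material
2 | (2E)-but-2-en-1-yl methyl carbonate | C/C=C/COC(=O)OC | intermediate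
3 | dimethyl malonate (dimethyl propanedioate) | COC(=O)CC(=O)OC | starting material
4 | dimethyl 2-[(2R)-but-3-en-2-yl]propanedioate | C=C[C@@H](C)C(C(=O)OC)C(=O)OC | intermediate
5 | methyl propiolate (methyl prop-2-ynoate) | C#CC(=O)OC | starting material
6 | trimethyl (1E,4R)-4-methylhexa-1,5-diene-1,3,3-tricarboxylate | C=C[C@@H](C)C(C(=O)OC)(C(=O)OC)/C=C/C(=O)OC | intermediate
7 | dimethyl 2-[(2R)-but-3-en-2-yl]-2-[(1E)-3-hydroxyprop-1-en-1-yl]propanedioate | C=C[C@@H](C)C(C(=O)OC)(C(=O)OC)/C=C/CO | intermediate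
8 | dimethyl 2-[(2R)-but-3-en-2-yl]-2-[(1E)-3-{[tert-butyl(dimethyl)silyl]oxy}prop-1-en-1-yl]propanedioate | C=C[C@@H](C)C(C(=O)OC)(C(=O)OC)/C=C/CO[Si](C)(C)C(C)(C)C | intermediate
9 | 2-iodoprop-1-ene | C=C(C)I | starting material
10 | dimethyl 2-[(2R)-4-(9-borabicyclo[3.3.1]nonan-9-yl)butan-2-yl]-2-[(1E)-3-{[tert-butyl(dimethyl)silyl]oxy}prop-1-en-1-yl]propanedioate | C1CCC2CCCC1B2CC[C@@H](C)C(C(=O)OC)(C(=O)OC)/C=C/CO[Si](C)(C)C(C)(C)C | intermediate
11 | dimethyl 2-[(1E)-3-{[tert-butyl(dimethyl)silyl]oxy}prop-1-en-1-yl]-2-[(2R)-6-methyl-5-oxohept-6-en-2-yl]propanedioate | C=C(C)C(=O)CC[C@@H](C)C(C(=O)OC)(C(=O)OC)/C=C/CO[Si](C)(C)C(C)(C)C | intermediate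
12 | dimethyl 2-[(1E)-3-bromoprop-1-en-1-yl]-2-[(2R)-6-methyl-5-oxohept-6-en-2-yl]propanedioate | C=C(C)C(=O)CC[C@@H](C)C(C(=O)OC)(C(=O)OC)/C=C/CBr | intermediate
13 | allylchromium dichloride of 12 (CrCl2 in place of Br on the allylic CH2; trivalent chromium) | C=C(C)C(=O)CC[C@@H](C)C(C(=O)OC)(C(=O)OC)/C=C/C[Cr](Cl)Cl | intermediate
14 | dichlorochromium alkoxide of dimethyl (2R,3S,6R)-2-ethenyl-3-hydroxy-6-methyl-3-(prop-1-en-2-yl)cyclohexane-1,1-dicarboxylate | C=C(C)[C@]1(O[Cr](Cl)Cl)CC[C@@H](C)C(C(=O)OC)(C(=O)OC)[C@H]1C=C | intermediate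
15 | methyl (1R,2R,5S,8R)-8-ethenyl-2-methyl-7-oxo-5-(prop-1-en-2-yl)-6-oxabicyclo[3.2.1]octane-1-carboxylate | C=C(C)[C@@]12CC[C@@H](C)[C@@](C(=O)OC)(C(=O)O1)[C@H]2C=C | intermediate
16 | (1R,2R,5S,8R)-8-ethenyl-2-methyl-7-oxo-5-(prop-1-en-2-yl)-6-oxabicyclo[3.2.1]octane-1-carboxylic acid | C=C(C)[C@@]12CC[C@@H](C)[C@@](C(=O)O)(C(=O)O1)[C@H]2C=C | intermediate
17 | (1S,2R,5S,8R)-8-ethenyl-2-methyl-7-oxo-5-(prop-1-en-2-yl)-6-oxabicyclo[3.2.1]octane-1-carbonyl chloride | C=C(C)[C@@]12CC[C@@H](C)[C@@](C(=O)Cl)(C(=O)O1)[C@H]2C=C | intermediate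
18 | (1R,2R,5S,8R)-8-ethenyl-2-methyl-7-oxo-5-(prop-1-en-2-yl)-6-oxabicyclo[3.2.1]octane-1-carbaldehyde | C=C(C)[C@@]12CC[C@@H](C)[C@@](C=O)(C(=O)O1)[C@H]2C=C | intermediate
19 | methyl acrylate (methyl prop-2-enoate) | C=CC(=O)OC | starting material
20 | methyl (2E)-3-[(1R,2R,5S,8R)-1-formyl-2-methyl-7-oxo-5-(prop-1-en-2-yl)-6-oxabicyclo[3.2.1]octan-8-yl]prop-2-enoate | C=C(C)[C@@]12CC[C@@H](C)[C@@](C=O)(C(=O)O1)[C@H]2/C=C/C(=O)OC | intermediate
21 | methyl (2E)-3-[(1R,2R,5S,8R)-1-ethenyl-2-methyl-7-oxo-5-(prop-1-en-2-yl)-6-oxabicyclo[3.2.1]octan-8-yl]prop-2-enoate | C=C(C)[C@@]12CC[C@@H](C)[C@@](C=C)(C(=O)O1)[C@H]2/C=C/C(=O)OC | intermediate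
22 | methyl 3-[(1R,2R,5S,8R)-1-ethenyl-2-methyl-7-oxo-5-(prop-1-en-2-yl)-6-oxabicyclo[3.2.1]octan-8-yl]propanoate | C=C(C)[C@@]12CC[C@@H](C)[C@@](C=C)(C(=O)O1)[C@H]2CCC(=O)OC | intermediate
23 | 3-bromofuran-2(5H)-one | O=C1OCC=C1Br | starting material
24 | methyl 3-[(1R,2R,5S,8R)-1-{2-[bis(3-methylbutan-2-yl)boranyl]ethyl}-2-methyl-7-oxo-5-(prop-1-en-2-yl)-6-oxabicyclo[3.2.1]octan-8-yl]propanoate | C=C(C)[C@@]12CC[C@@H](C)[C@@](CCB(C(C)C(C)C)C(C)C(C)C)(C(=O)O1)[C@H]2CCC(=O)OC | intermediate
25 | methyl 3-[(1R,2R,5S,8R)-2-methyl-7-oxo-1-[2-(2-oxo-2,5-dihydrofuran-3-yl)ethyl]-5-(prop-1-en-2-yl)-6-oxabicyclo[3.2.1]octan-8-yl]propanoate (CNP0209666.1) | C=C(C)[C@@]12CC[C@@H](C)[C@@](CCC3=CCOC3=O)(C(=O)O1)[C@H]2CCC(=O)OC | target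

**Step count and risks**

Total step count: 14.
Longest linear sequence: 14 steps, from 1 (the route is linear; 3, 5, 9, 19 and 23 enter as building blocks).

Steps most likely to fail:

1. Step 8. The ring closure may run through a trans-fused chromium transition state (E σ-allyl form, chair) that places the oxygen equatorial and the isopropenyl group axial. That would mean poor facial selectivity and an alkoxide that can reach neither ester; acyl transfer from the chromium alkoxide may also stall. Fallback: the nucleophile is changed to an allylsilane and the ketone is activated by a Lewis acid (intramolecular Hosomi–Sakurai reaction, open transition state in which only the carbocyclic chair decides), with lactonisation as a separate base step. It sets out from 7. Palladium-catalysed silylation of the allylic alcohol with hexamethyldisilane [Pd(BF4)2(MeCN)4, DMSO/MeOH] should give dimethyl 2-[(2R)-but-3-en-2-yl]-2-[(1E)-3-(trimethylsilyl)prop-1-en-1-yl]propanedioate F1. Hydroboration with 9-BBN to the alkylborane dimethyl 2-[(2R)-4-(9-borabicyclo[3.3.1]nonan-9-yl)butan-2-yl]-2-[(1E)-3-(trimethylsilyl)prop-1-en-1-yl]propanedioate F2 and carbonylative coupling with 9 under the conditions of step 6 lead to dimethyl 2-[(2R)-6-methyl-5-oxohept-6-en-2-yl]-2-[(1E)-3-(trimethylsilyl)prop-1-en-1-yl]propanedioate F3. TiCl4 in CH2Cl2 at −78 °C closes the ring to dimethyl (2R,3S,6R)-2-ethenyl-3-hydroxy-6-methyl-3-(prop-1-en-2-yl)cyclohexane-1,1-dicarboxylate F4. NaH in THF then closes the lactone, and the route is rejoined at 15.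

2. Step 14. Hydroboration may not discriminate well enough between the C1 vinyl and the isopropenyl group, and the bromobutenolide or the product may be degraded by base during transmetallation. Fallback: the butenolide is assembled by olefination and double-bond migration, without boron or a coupling. It sets out from 22. Aldehyde-selective Wacker oxidation [PdCl2(PhCN)2, CuCl2, AgNO2, O2, tBuOH/MeNO2], which does not engage 1,1-disubstituted alkenes, should give methyl 3-[(1R,2R,5S,8R)-2-methyl-7-oxo-1-(2-oxoethyl)-5-(prop-1-en-2-yl)-6-oxabicyclo[3.2.1]octan-8-yl]propanoate F5. Wittig reaction with 3-(triphenylphosphoranylidene)oxolan-2-one gives methyl 3-[(1R,2R,5S,8R)-2-methyl-7-oxo-1-[(2E)-2-(2-oxooxolan-3-ylidene)ethyl]-5-(prop-1-en-2-yl)-6-oxabicyclo[3.2.1]octan-8-yl]propanoate F6. RhCl3·3H2O in hot ethanol then moves the exocyclic double bond into the ring, and the route is rejoined at 25.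

3. Step 3. Addition of the hindered tertiary carbanion may be slow, so that the propiolate oligomerises, and convergence of the alkene geometry may be incomplete. Fallback: the three-carbon unit is brought in at the aldehyde oxidation level through a more reactive acceptor. It sets out from 4. Base-catalysed Michael addition to acrolein (NaOMe cat., MeOH, 0 °C) should give dimethyl 2-[(2R)-but-3-en-2-yl]-2-(3-oxopropyl)propanedioate F7. Dehydrogenation with IBX in DMSO at 65 °C gives dimethyl 2-[(2R)-but-3-en-2-yl]-2-[(1E)-3-oxoprop-1-en-1-yl]propanedioate F8. Luche reduction (NaBH4, CeCl3·7H2O, MeOH, −40 °C) then rejoins the route at 7, so that step 4 is bypassed as well.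

**Further compounds**

F1 | step 8 | dimethyl 2-[(2R)-but-3-en-2-yl]-2-[(1E)-3-(trimethylsilyl)prop-1-en-1-yl]propanedioate | C=C[C@@H](C)C(C(=O)OC)(C(=O)OC)/C=C/C[Si](C)(C)C
F2 | step 8 | dimethyl 2-[(2R)-4-(9-borabicyclo[3.3.1]nonan-9-yl)butan-2-yl]-2-[(1E)-3-(trimethylsilyl)prop-1-en-1-yl]propanedioate | C1CCC2CCCC1B2CC[C@@H](C)C(C(=O)OC)(C(=O)OC)/C=C/C[Si](C)(C)C
F3 | step 8 | dimethyl 2-[(2R)-6-methyl-5-oxohept-6-en-2-yl]-2-[(1E)-3-(trimethylsilyl)prop-1-en-1-yl]propanedioate | C=C(C)C(=O)CC[C@@H](C)C(C(=O)OC)(C(=O)OC)/C=C/C[Si](C)(C)C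
F4 | step 8 | dimethyl (2R,3S,6R)-2-ethenyl-3-hydroxy-6-methyl-3-(prop-1-en-2-yl)cyclohexane-1,1-dicarboxylate | C=C(C)[C@]1(O)CC[C@@H](C)C(C(=O)OC)(C(=O)OC)[C@H]1C=C
F5 | step 14 | methyl 3-[(1R,2R,5S,8R)-2-methyl-7-oxo-1-(2-oxoethyl)-5-(prop-1-en-2-yl)-6-oxabicyclo[3.2.1]octan-8-yl]propanoate | C=C(C)[C@@]12CC[C@@H](C)[C@@](CC=O)(C(=O)O1)[C@H]2CCC(=O)OC
F6 | step 14 | methyl 3-[(1R,2R,5S,8R)-2-methyl-7-oxo-1-[(2E)-2-(2-oxooxolan-3-ylidene)ethyl]-5-(prop-1-en-2-yl)-6-oxabicyclo[3.2.1]octan-8-yl]propanoate | C=C(C)[C@@]12CC[C@@H](C)[C@@](C/C=C3/C(=O)OCC3)(C(=O)O1)[C@H]2CCC(=O)OC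
F7 | step 3 | dimethyl 2-[(2R)-but-3-en-2-yl]-2-(3-oxopropyl)propanedioate | C=C[C@@H](C)C(C(=O)OC)(C(=O)OC)CCC=O
F8 | step 3 | dimethyl 2-[(2R)-but-3-en-2-yl]-2-[(1E)-3-oxoprop-1-en-1-yl]propanedioate | C=C[C@@H](C)C(C(=O)OC)(C(=O)OC)/C=C/C=O
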